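**Assumption (one line):** the minor ring diastereomers from the Diels–Alder step and the C14 epimer from the final halogenation are removed by chromatography.

## Retrosynthetic overview
1. The C14-Br / C15-Cl pair comes from Markovnikov bromochlorination of a homoprenyl (prenyl-terminated) side chain in the last step.
2. The 7-oxabicyclo[2.2.1]heptane is closed late, by intramolecular alkoxymercuration of the C10-OH onto the ring trisubstituted alkene (C7=C8).
3. The cyclohexene is the key ring, built by an endo-selective Diels–Alder between a linalool-derived diene (carries the C3 stereocentre and C1–C5) and geranial-derived enone 7 (carries C10–C15).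
4. Ring order: carbocycle (Diels–Alder) first, then the oxa-bridge. The acetyl group on the dienophile is converted to the C10 oxygen by Baeyer–Villiger oxidation.

## Route

**Step 1**
Reactants: 1 (S)-linalool
Product: 2 (2E,6S)-8-hydroxylinalool
Conditions: SeO₂ (cat.), TBHP, CH₂Cl₂, rt
Reagents that add atoms: tert-butyl hydroperoxide, CC(C)(C)OO (oxygen source)
Why: Riley allylic oxidation hits the methyl trans to the chain, giving the E-allylic alcohol; the tertiary C3 carbinol is untouched, so its (S) configuration is carried through.

**Step 2**
Reactants: 2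
Product: 3 (2E,6S)-6-hydroxy-2,6-dimethylocta-2,7-dienal
Conditions: MnO₂, CH₂Cl₂, rt
Reagents that add atoms: none
Why: MnO₂ selectively oxidises the primary allylic alcohol to the enal, leaving the tertiary alcohol and vinyl group alone.

**Step 3**
Reactants: 3
Product: 4 (3S,6E)-3,7-dimethylnona-1,6,8-trien-3-ol (diene)
Conditions: Ph₃P=CH₂ (from Ph₃PCH₃Br, KOtBu), THF, 0 °C
Reagents that add atoms: methylenetriphenylphosphorane, C=P(c1ccccc1)(c1ccccc1)c1ccccc1 (adds CH₂)
Why: Wittig methylenation keeps the E geometry at C6=C7, giving a 1-alkyl-2-methyl diene that can reach s-cis.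

**Step 4**
Reactants: 5 geranial ((E)-citral)
Product: 6 (3E)-4,8-dimethylnona-3,7-dien-2-ol
Conditions: MeMgBr, THF, –78 °C → 0 °C
Reagents that add atoms: methylmagnesium bromide, C[Mg]Br (adds CH₃)
Why: Grignard 1,2-addition to the enal leaves the E-trisubstituted alkene and the prenyl terminus intact; the new carbinol is destroyed in the next step.

**Step 5**
Reactants: 6
Product: 7 (3E)-4,8-dimethylnona-3,7-dien-2-one
Conditions: MnO₂, CH₂Cl₂, rt
Reagents that add atoms: none
Why: Allylic oxidation gives the enone with acetyl cis to the ring methyl (E alkene); this sets up the endo relationships in step 6.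

**Step 6**
Reactants: 4 (diene) + 7 (enone)
Product: 8, the cyclohexene adduct (ring numbered from the acetyl-bearing carbon):
1-acetyl-2-methyl-2-(4-methylpent-3-en-1-yl)-3-[(3S)-3-hydroxy-3-methylpent-4-en-1-yl]-4-methylcyclohex-4-ene.
Relative stereochemistry: the C3 side chain, 2-Me and acetyl are cis; the homoprenyl group is trans to them.
Conditions: Me₂AlCl (2.2 equiv), CH₂Cl₂, –78 → –20 °C
Reagents that add atoms: none (Lewis acid is not retained)
Why: Lewis-acid Diels–Alder in which the enone β-carbon (C11) bonds the diene terminus C6 (para-directing effect of the 2-methyl group) and C10 bonds C9. The ketone-endo transition state with E-diene and E-enone puts the side chain, Me and acetyl all cis and the homoprenyl trans, which is the relative configuration at a, b and c in the target. The remote (S)-C3 gives only a modest facial bias, so the two ring diastereomers are separated and the one drawn is carried forward.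

**Step 7**
Reactants: 8
Product: 9, the acetate of 8 (C10-OAc in place of C10-acetyl, same configuration)
Conditions: Sn-β zeolite (cat.), 30% H₂O₂, 1,4-dioxane, 70 °C
Reagents that add atoms: hydrogen peroxide, OO (adds O)
Why: Baeyer–Villiger oxidation migrates the secondary ring carbon in preference to methyl, with retention, so the acetyl becomes OAc at C10 with the same configuration. Sn-β activates H₂O₂ for Baeyer–Villiger without epoxidising the three alkenes.

**Step 8**
Reactants: 9
Product: 10 (C10 free alcohol: 2-methyl-2-(4-methylpent-3-en-1-yl)-3-[(3S)-3-hydroxy-3-methylpent-4-en-1-yl]-4-methylcyclohex-4-en-1-ol)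
Conditions: K₂CO₃, MeOH, rt
Reagents that add atoms: none
Why: Mild methanolysis removes the acetate; C10 is no longer α to a carbonyl, so its configuration is stable.

**Step 9**
Reactants: 10
Product: 11, (3S)-5-[1,3-dimethyl-3-(4-methylpent-3-en-1-yl)-7-oxabicyclo[2.2.1]heptan-2-yl]-3-methylpent-1-en-3-ol
Conditions: Hg(OAc)₂, THF, 0 °C → rt; then NaOH(aq), NaBH₄, 0 °C
Reagents that add atoms: none (Hg is removed; the hydrogen comes from NaBH₄)
Why: Intramolecular alkoxymercuration. The C10-OH adds to the tertiary alkene carbon C7 (Markovnikov) on the same face, and demercuration then places H at C8 (net hydroalkoxylation, an isomerisation). The bridge configuration at C7 is dictated by the bicycle, and the C10-OH, the side chain (a) and the methyl (b) end up exo, which matches the target.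

**Step 10**
Reactants: 11
Product: 12 (target)
Conditions: NBS (1.05 equiv), Et₄NCl (3 equiv), CH₂Cl₂, –40 °C
Reagents that add atoms: N-bromosuccinimide, BrN1C(=O)CCC1=O (Br); tetraethylammonium chloride, CC[N+](CC)(CC)CC.[Cl-] (Cl)
Why: Electrophilic bromochlorination. Bromonium forms on the electron-rich prenyl alkene rather than the hindered vinyl, and chloride opens it at the tertiary carbon (Markovnikov, anti), giving C14-Br / C15-Cl. The core biases the C14 face only weakly, so the C14 epimers are separated and (14S) is kept.

## Consistency check
- Ring sizes: cyclohexene (step 6) → 7-oxabicyclo[2.2.1]heptane (step 9).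
- Substituents: 1-Me on the bridgehead, 3-Me and the 3-chain on the quaternary carbon, and the pentenol side chain on C2 all match the target.
- Formulae: 4 (C₁₁H₁₈O) + 7 (C₁₁H₁₈O) = 8 (C₂₂H₃₆O₂); 9 adds O; 10 loses C₂H₂O; 11 is isomeric with 10; 11 + BrCl = 12 (C₂₀H₃₄BrClO₂), the target.
- Stereocentres:
  - C3: (S), from linalool, never touched.
  - a, b, c: set in step 6.
  - f: set in step 9 by the bridge.
  - C14: set in step 10.

## Compound list
1 | (S)-linalool | C=C[C@@](C)(O)CCC=C(C)C | starting material
2 | (2E,6S)-8-hydroxylinalool | C=C[C@@](C)(O)CC/C=C(\C)CO | intermediate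
3 | (2E,6S)-6-hydroxy-2,6-dimethylocta-2,7-dienal | C=C[C@@](C)(O)CC/C=C(\C)C=O | intermediate
4 | (3S,6E)-3,7-dimethylnona-1,6,8-trien-3-ol | C=C[C@@](C)(O)CC/C=C(\C)C=C | intermediate
5 | geranial | O=C/C=C(\C)CCC=C(C)C | starting material
6 | (3E)-4,8-dimethylnona-3,7-dien-2-ol (racemic carbinol) | CC(O)/C=C(\C)CCC=C(C)C | intermediate
7 | (3E)-4,8-dimethylnona-3,7-dien-2-one | CC(=O)/C=C(\C)CCC=C(C)C | intermediate
8 | Diels–Alder adduct (acetyl cyclohexene) | C=C[C@@](C)(O)CC[C@H]1[C@](C)(CCC=C(C)C)[C@@H](C(C)=O)CC=C1C | intermediate
9 | C10 acetate of 8 | C=C[C@@](C)(O)CC[C@H]1[C@](C)(CCC=C(C)C)[C@@H](OC(C)=O)CC=C1C | intermediate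
10 | C10 alcohol (cyclohexenol) | C=C[C@@](C)(O)CC[C@H]1[C@](C)(CCC=C(C)C)[C@@H](O)CC=C1C | intermediate
11 | oxa-bridged homoprenyl compound | C=C[C@@](C)(O)CC[C@H]1[C@](C)(CCC=C(C)C)[C@@H]2CC[C@@]1(C)O2 | intermediate
12 | target | C=C[C@@](C)(O)CC[C@H]1[C@](C)(CC[C@H](Br)C(C)(C)Cl)[C@@H]2CC[C@@]1(C)O2 | target

## Totals
Total steps: 10. Longest linear sequence: 8 steps (1 → 2 → 3 → 4 → 8 → 9 → 10 → 11 → 12).

## Three steps most likely to fail
1. **Step 6 (Diels–Alder).** Risks are regiochemistry (C6–C10/C9–C11 instead of C6–C11/C9–C10), the hindered vicinal tertiary/quaternary bond, and a near-1:1 ring diastereomer ratio. Fallback (different approach): intramolecular furan Diels–Alder of furfuryl (E)-geranate. The tether fixes the f–a / c–b connectivity and gives the exo lactone with the same relative stereochemistry, at the cost of extra steps to rebuild the side chain and convert the lactone CH₂–O into the bridgehead methyl.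
2. **Step 9 (oxymercuration cyclisation).** The boat transition state is needed for the 1,4-bridge, and the prenyl alkene competes. Fallback (different approach): Markovnikov hydration of the ring alkene to the 1,4-diol, then TsOH cyclodehydration through the tertiary cation.
3. **Step 10 (bromochlorination).** Chemoselectivity and the C14 diastereoselectivity are poor. Fallback (different approach): bio-inspired vanadium haloperoxidase bromochlorination of 11, which mimics the biosynthesis and controls the C14 face.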